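**Retrosynthetic overview**
1. Numbering (forward order): 1 3,4,5-trimethoxybenzaldehyde, 2 5-ethynyl-1,2,3-trimethoxybenzene, 3 5-iodovanillin, 4 the o-alkynylphenol, 5 ocophyllal B.
2. 5 ⇒ 4: open the furan ring at the O1–C2 bond and cut the C3–CH3 bond at the same time (forward: methylative 5-endo-dig oxypalladation, the C–O ring closure being the key step).
3. 4 ⇒ 2 + 3: C(sp)–C(sp2) disconnection (Sonogashira); 3 already carries the phenol oxygen, the 7-methoxy group and the 5-formyl group.
4. 2 ⇒ 1: one-carbon homologation of the aldehyde to the terminal alkyne.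
5. Ring order: both benzene rings are bought; the furan ring is the only ring made, in the last step.

Assumption: the target SMILES contains no stereocentre and no stereogenic double bond, so the compound is achiral and no stereocontrol is needed.

**Route**

Step 1
Reactants: 1 3,4,5-trimethoxybenzaldehyde
Product: 2 5-ethynyl-1,2,3-trimethoxybenzene
Conditions: dimethyl (1-diazo-2-oxopropyl)phosphonate (1.2 equiv), K2CO3 (2 equiv), MeOH, 0 °C to rt, 12 h
Reagents that add atoms: dimethyl (1-diazo-2-oxopropyl)phosphonate, CC(=O)C(=[N+]=[N-])P(=O)(OC)OC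
Why: Seyferth–Gilbert homologation in its Ohira–Bestmann form: methoxide cleaves the acetyl group, the resulting diazomethylphosphonate anion olefinates the non-enolisable aldehyde, and loss of N2 with 1,2-hydrogen shift gives the terminal alkyne; no stereocentre is involved.

Step 2
Reactants: 2 5-ethynyl-1,2,3-trimethoxybenzene; 3 5-iodovanillin (4-hydroxy-3-iodo-5-methoxybenzaldehyde)
Product: 4 4-hydroxy-3-methoxy-5-[(3,4,5-trimethoxyphenyl)ethynyl]benzaldehyde
Conditions: 2 (1.15 equiv), PdCl2(PPh3)2 (2 mol %), CuI (1 mol %), Et3N (3 equiv), degassed THF, 20 °C, 6 h; aq NH4Cl wash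
Reagents that add atoms: none
Why: Sonogashira coupling: the aryl iodide adds to zerovalent palladium at room temperature, and low copper loading and low temperature keep the free o-alkynylphenol from cyclising early; the aldehyde and methyl ethers are inert.

Step 3
Reactants: 4 4-hydroxy-3-methoxy-5-[(3,4,5-trimethoxyphenyl)ethynyl]benzaldehyde
Product: 5 ocophyllal B (7-methoxy-3-methyl-2-(3,4,5-trimethoxyphenyl)-1-benzofuran-5-carbaldehyde)
Conditions: Pd(OAc)2 (10 mol %), MeB(OH)2 (3 equiv), 1,4-benzoquinone (1.5 equiv), KOAc (0.5 equiv), tert-amyl alcohol, 60 °C, N2; 4 added by syringe pump over 3 h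
Reagents that add atoms: methylboronic acid, CB(O)O
Why: Proposed new method: methylative oxypalladation, in which methylboronic acid transmetalates to Pd(OAc)2 to give MePd(OAc) of divalent palladium, this π-acid binds the alkyne, and the ortho phenol oxygen can only reach the distal alkyne carbon bearing the trimethoxyphenyl group (5-endo-dig anti-oxypalladation), which forms the O1–C2 bond and the furan ring and places palladium on C3; C(sp2)–CH3 reductive elimination from (benzofuran-3-yl)Pd(Me) then installs the 3-methyl group (methyl has no β-hydrogen, and benzoquinone promotes this step), and benzoquinone returns zerovalent palladium to the divalent state; slow addition of the phenol and the absence of chelating nitrogen ligands disfavour protonolysis of the C3–Pd bond; the closest known reaction types are the Cacchi annulation and the oxidative oxypalladation/cross-coupling cascades of 2-alkynylphenols with alkenes or arylboron reagents, together with benzoquinone-promoted methyl transfer from methylboron reagents in C–H methylation; no stereocentre is formed.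

**Compound list**
1 | 3,4,5-trimethoxybenzaldehyde | COc1cc(C=O)cc(OC)c1OC | starting material
2 | 5-ethynyl-1,2,3-trimethoxybenzene | COc1cc(C#C)cc(OC)c1OC | intermediate
3 | 5-iodovanillin (4-hydroxy-3-iodo-5-methoxybenzaldehyde) | COc1cc(C=O)cc(I)c1O | starting material
4 | 4-hydroxy-3-methoxy-5-[(3,4,5-trimethoxyphenyl)ethynyl]benzaldehyde | COc1cc(C=O)cc(C#Cc2cc(OC)c(OC)c(OC)c2)c1O | intermediate
5 | ocophyllal B (7-methoxy-3-methyl-2-(3,4,5-trimethoxyphenyl)-1-benzofuran-5-carbaldehyde) | COc1cc(-c2oc3c(OC)cc(C=O)cc3c2C)cc(OC)c1OC | target

**Totals**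
Total step count: 3. Longest linear sequence: 3 steps (1 → 2 → 4 → 5); 3 enters at step 2.

**Steps most likely to fail, with fallbacks**

Step 3 (proposed new step, highest risk). The main danger is protonolysis of the C3–Pd bond before methyl transfer, which would give the 3-unsubstituted benzofuran; methyl homocoupling would also consume reagent. The fallback uses known chemistry, sets out from 4 and returns at 5. Iodocyclisation of 4 with I2 (2 equiv) and NaHCO3 (2 equiv) in MeCN at 20 °C closes the same O1–C2 bond and gives 3-iodo-7-methoxy-2-(3,4,5-trimethoxyphenyl)-1-benzofuran-5-carbaldehyde F1. Suzuki–Miyaura methylation of this iodide with trimethylboroxine, PdCl2(dppf) (5 mol %) and K2CO3 in dioxane at 100 °C then gives 5; the aldehyde tolerates both operations.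

Step 2. The free o-alkynylphenol may partly cyclise under copper and amine to the 3-unsubstituted benzofuran, and 2 may undergo Glaser dimerisation. The fallback masks the phenol; it sets out from 3 and returns at 4. Acetylation of 3 (Ac2O, pyridine, cat. DMAP, CH2Cl2, rt) gives 4-formyl-2-iodo-6-methoxyphenyl acetate F2. Sonogashira coupling of this acetate with 2 (PdCl2(PPh3)2, CuI, Et3N, THF, 40 °C) gives 4-formyl-2-methoxy-6-[(3,4,5-trimethoxyphenyl)ethynyl]phenyl acetate F3, which cannot cyclise. Brief methanolysis (K2CO3 1.1 equiv, MeOH, 0 °C, then work-up at pH 5) releases 4 in the absence of any metal.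

Step 1. The homologation may stall or give lower yields on scale. The fallback is the Corey–Fuchs sequence; it sets out from 1 and returns at 2. Treatment of 1 with CBr4 and PPh3 in CH2Cl2 at 0 °C gives 5-(2,2-dibromovinyl)-1,2,3-trimethoxybenzene F4. n-BuLi (2.2 equiv) in THF at −78 °C followed by aqueous NH4Cl converts this dibromoalkene into 2 by bromine–lithium exchange and carbenoid rearrangement.

**Further compounds**
F1 | step 3 | 3-iodo-7-methoxy-2-(3,4,5-trimethoxyphenyl)-1-benzofuran-5-carbaldehyde | COc1cc(-c2oc3c(OC)cc(C=O)cc3c2I)cc(OC)c1OC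
F2 | step 2 | 4-formyl-2-iodo-6-methoxyphenyl acetate | COc1cc(C=O)cc(I)c1OC(C)=O
F3 | step 2 | 4-formyl-2-methoxy-6-[(3,4,5-trimethoxyphenyl)ethynyl]phenyl acetate | COc1cc(C=O)cc(C#Cc2cc(OC)c(OC)c(OC)c2)c1OC(C)=O
F4 | step 1 | 5-(2,2-dibromovinyl)-1,2,3-trimethoxybenzene | COc1cc(C=C(Br)Br)cc(OC)c1OC
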